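## Retrosynthetic overview

1. Target 22 comes from the glycal-type allylic alcohol 21 by a Ferrier-type reductive transposition that sets C10; 21 comes from dihydropyranone 20.
2. Pyran ring: the C10–O11 bond is made by cyclodehydration of a δ-hydroxy-1,3-diketone (19), assembled from aldehyde 12 and enone 15 by aldol addition and oxidation.
3. Lactone bridge: the C13–O15 bond is made by transannular lactonisation of the cis-1,4 hydroxy ester obtained from ketol 9.
4. Carbocycle: 9 comes from a new asymmetric Michael/aldol annulation of the α-alkoxy acetoacetate 3 (C12–O11 bond by O–H insertion) with alkylidene-cyclopentanone 7.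
5. Ring order: cyclopentane (purchased) → cyclohexane → lactone bridge → dihydropyran.

Assumption: atom labels (C10, O11, C12, C13, O15, C16 … C27) are the positions of the atoms in the target SMILES, and compounds 1, 2, 4, 5, 13 and 14 are bought.

## Route

Step 1
Reactants: 1 ethyl 2-diazo-3-oxobutanoate; 2 (4-methoxyphenyl)methanol
Product: 3 ethyl 2-[(4-methoxybenzyl)oxy]-3-oxobutanoate
Conditions: Rh2(OAc)4 (1 mol%), CH2Cl2, 40 °C
Reagents that add atoms: none
Why: Rhodium-carbenoid O–H insertion of an acceptor/acceptor diazo compound into a benzylic alcohol forms the C12–O11 bond; the new centre is enolisable and needs no control.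

Step 2
Reactants: 4 1,4-dioxaspiro[4.4]nonan-7-one; 5 2,2-dimethoxyacetaldehyde
Product: 7 (8E)-8-(2,2-dimethoxyethylidene)-1,4-dioxaspiro[4.4]nonan-7-one, via aldol adduct 6 (not isolated)
Conditions: pyrrolidine (20 mol%), AcOH (20 mol%), MeOH/H2O, 25 °C
Reagents that add atoms: none
Why: Amine-catalysed cross-aldol condensation; the enamine forms at the α-carbon remote from the ketal and dehydration gives the conjugated E-alkylidene ketone.

Step 3
Reactants: 3 ethyl 2-[(4-methoxybenzyl)oxy]-3-oxobutanoate; 7 (8E)-8-(2,2-dimethoxyethylidene)-1,4-dioxaspiro[4.4]nonan-7-one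
Product: 9 ethyl 7-(dimethoxymethyl)-3a-hydroxy-6-[(4-methoxybenzyl)oxy]-5-oxooctahydrospiro[indene-2,2'-[1,3]dioxolane]-6-carboxylate (cis-fused; 3a-OH cis to the ester; CH(OMe)2 equatorial), via Michael adduct 8 (not isolated)
Conditions: 9-O-(phenanthren-9-yl)cupreidine (10 mol%), toluene, 0 °C; then DBU (20 mol%), 0 → 25 °C
Reagents that add atoms: none
Why: Proposed new method: the bifunctional cinchona base deprotonates 3 and hydrogen-bonds the s-cis enone of 7, so the chelated enolate adds through one face (asymmetric Michael addition, sets C12 and C22 with CH(OMe)2 anti to the PMB ether); catalytic DBU then lets C21 epimerise and the methyl ketone close on the cyclopentanone in a reversible 6-exo aldol addition that settles in the most stable cis-fused ketol (chair with CH(OMe)2, C20 and OPMB equatorial; sets C21 and C16, OH cis to H21 and to the ester); the closest known reactions are cinchona-catalysed Michael additions of α-substituted β-keto esters to enones and amine-mediated domino Michael–aldol (Robinson-type) annulations, not yet shown for an α-alkoxy β-keto ester with a 2-alkylidenecyclopentanone.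

Step 4
Reactants: 9 ketol from step 3
Product: 11 PMB-protected hydroxy lactone (C13–O15 lactone-bridged cis-hydrindane; C12–OPMB, C27–OH as both epimers, C18 ethylene ketal, C23 as CH(OMe)2), via diol 10 (not isolated)
Conditions: NaBH4, EtOH, 0 °C; work-up; then KOt-Bu (20 mol%), THF, 4 Å MS, 25 °C
Reagents that add atoms: none
Why: Borohydride reduction removes the C27 ketone (configuration irrelevant, re-oxidised in step 8) so the base cannot trigger β-elimination, and only the tertiary alkoxide that is 1,4-cis to the axial ester closes the 2-oxabicyclo[2.2.2]octanone by transannular lactonisation (transesterification), which also removes stereoisomeric ketols.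

Step 5
Reactants: 11 PMB-protected hydroxy lactone
Product: 12 lactone keto aldehyde (C12–OH, C27–OH as both epimers, C18 ketone, C23 aldehyde)
Conditions: TFA/CH2Cl2/H2O (10:10:1), 0 → 25 °C
Reagents that add atoms: water, O
Why: Acidolysis of the PMB ether and hydrolysis of the acetal and ketal; the bridgehead carbinol cannot dehydrate and C22 stays in its favoured configuration (CHO anti to C20).

Step 6
Reactants: 13 non-1-ene; 14 pent-1-en-3-one
Product: 15 (4E)-dodec-4-en-3-one
Conditions: second-generation Hoveyda–Grubbs catalyst [RuCl2(=CH-C6H4-2-O-i-Pr)(H2IMes)] (2 mol%), CH2Cl2, 40 °C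
Reagents that add atoms: none
Why: Olefin cross-metathesis of a terminal alkene with an enone is reliably E-selective.

Step 7
Reactants: 12 lactone keto aldehyde; 15 (4E)-dodec-4-en-3-one
Product: 18 aldol adduct (C22 carries CH(OH)–CH(CH3)–C(=O)–(E)-CH=CH–C7H15; mixture at C23, C24, C27), via boron enolate 16 (not isolated), via boron aldolate 17 (not isolated)
Conditions: 15 (3 equiv), (c-C6H11)2BCl, Et3N, Et2O, −78 → 0 °C; then 12, −78 → −20 °C; MeOH, pH 7 buffer
Reagents that add atoms: none
Why: Boron-mediated aldol addition; the enol borinate adds only to the aldehyde (ketone and lactone are inert) and the new centres C23 and C24 are destroyed later.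

Step 8
Reactants: 18 aldol adduct
Product: 20 dihydropyranone (O11–C10(nonenyl)=C24(CH3)–C23(=O) ring fused at C12–C22; ketones at C18 and C27), via tetraketone 19 (not isolated)
Conditions: Dess–Martin periodinane (3 equiv), CH2Cl2, 25 °C; then TsOH·H2O (10 mol%), 4 Å MS, 25 °C
Reagents that add atoms: none
Why: Dess–Martin oxidation gives the 2-methyl-1,3-diketone (C27 is oxidised as well), and acid-catalysed cyclodehydration of the δ-hydroxy-β-diketone (hemiketalisation of the C12 hydroxyl on C10, loss of water) forms the C10–O11 bond and the 2,3-dihydro-4H-pyran-4-one without a new stereocentre.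

Step 9
Reactants: 20 dihydropyranone
Product: 21 glycal-type triol (C23–OH as a mixture; C18–OH and C27–OH as in the target; enol ether C10=C24)
Conditions: NaBH4, CeCl3·7H2O, MeOH, −78 → −20 °C; AcOH quench at −78 °C
Reagents that add atoms: none
Why: Luche reduction gives 1,2-reduction of the vinylogous ester; hydride reaches C27 from the lactone-bridge side (the other face is blocked by H22 and the C20 methylene) and C18 from the convex face (the side of O15 and H21), which sets both carbinols as in the target.

Step 10
Reactants: 21 glycal-type triol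
Product: 22 target lactone
Conditions: Et3SiH (5 equiv), BF3·OEt2 (30 mol%), CH2Cl2, −78 °C; Et3N quench
Reagents that add atoms: none
Why: Ferrier-type reductive rearrangement (ionic hydrogenation): ionisation of the allylic hydroxyl gives the O11=C10–C24=C23 oxocarbenium ion and Et3SiH adds at C10 from the open face, away from the axial lactone carbonyl C13=O14, which sets C10 (nonenyl syn to C13) and moves the double bond to C23=C24; this is the kinetic epimer, so the reaction is quenched cold.

## Compound list

1 | ethyl 2-diazo-3-oxobutanoate | CCOC(=O)C(=[N+]=[N-])C(C)=O | starting material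
2 | (4-methoxyphenyl)methanol | COc1ccc(CO)cc1 | starting material
3 | ethyl 2-[(4-methoxybenzyl)oxy]-3-oxobutanoate (racemic, labile centre) | CCOC(=O)C(OCc1ccc(OC)cc1)C(C)=O | intermediate
4 | 1,4-dioxaspiro[4.4]nonan-7-one | O=C1CCC2(C1)OCCO2 | starting material
5 | 2,2-dimethoxyacetaldehyde | COC(OC)C=O | starting material
6 | 8-(1-hydroxy-2,2-dimethoxyethyl)-1,4-dioxaspiro[4.4]nonan-7-one (diastereomer mixture) | COC(OC)C(O)C1CC2(OCCO2)CC1=O | intermediate
7 | (8E)-8-(2,2-dimethoxyethylidene)-1,4-dioxaspiro[4.4]nonan-7-one | COC(OC)/C=C1\CC2(OCCO2)CC1=O | intermediate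
8 | ethyl 2-acetyl-4,4-dimethoxy-2-[(4-methoxybenzyl)oxy]-3-(7-oxo-1,4-dioxaspiro[4.4]nonan-8-yl)butanoate (C12, C22, C21 in the same sense as in 22) | CCOC(=O)[C@@](OCc1ccc(OC)cc1)(C(C)=O)[C@H](C(OC)OC)[C@H]1CC2(OCCO2)CC1=O | intermediate
9 | ethyl 7-(dimethoxymethyl)-3a-hydroxy-6-[(4-methoxybenzyl)oxy]-5-oxooctahydrospiro[indene-2,2'-[1,3]dioxolane]-6-carboxylate (cis-fused, 3a-OH cis to 6-CO2Et, 7-CH(OMe)2 trans to C1) | CCOC(=O)[C@@]1(OCc2ccc(OC)cc2)C(=O)C[C@]3(O)CC4(OCCO4)C[C@@H]3[C@H]1C(OC)OC | intermediate
10 | 5-hydroxy analogue of 9 (diol, both C27 epimers) | CCOC(=O)[C@@]1(OCc2ccc(OC)cc2)C(O)C[C@]3(O)CC4(OCCO4)C[C@@H]3[C@H]1C(OC)OC | intermediate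
11 | PMB-protected hydroxy lactone (lactone-bridged cis-hydrindane; C12–OPMB, C27–OH, C18 ethylene ketal, C23 = CH(OMe)2; C12, C16, C21, C22 as in 22) | COc1ccc(CO[C@@]23C(=O)O[C@]4(CC5(OCCO5)C[C@@H]4[C@H]2C(OC)OC)CC3O)cc1 | intermediate
12 | lactone keto aldehyde (C12–OH, C27–OH, C18 ketone, C23 aldehyde) | O[C@@]12C(=O)O[C@]3(CC(=O)C[C@@H]3[C@H]1C=O)CC2O | intermediate
13 | non-1-ene | C=CCCCCCCC | starting material
14 | pent-1-en-3-one | CCC(=O)C=C | starting material
15 | (4E)-dodec-4-en-3-one | CCC(=O)/C=C/CCCCCCC | intermediate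
16 | dicyclohexyl{[(2E,4E)-dodeca-2,4-dien-3-yl]oxy}borane | C/C=C(\C=C\CCCCCCC)OB(C1CCCCC1)C1CCCCC1 | intermediate
17 | O-dicyclohexylboryl derivative of 18 at C23 | O[C@@]12C(=O)O[C@]3(CC(=O)C[C@@H]3[C@H]1C(OB(C4CCCCC4)C4CCCCC4)C(C)C(=O)/C=C/CCCCCCC)CC2O | intermediate
18 | aldol adduct (C23–OH, C24–CH3, C10 ketone, (E)-nonenyl; C12–OH, C27–OH, C18 ketone) | O[C@@]12C(=O)O[C@]3(CC(=O)C[C@@H]3[C@H]1C(O)C(C)C(=O)/C=C/CCCCCCC)CC2O | intermediate
19 | tetraketone (ketones at C10, C18, C23, C27; C12–OH) | O[C@@]12C(=O)O[C@]3(CC(=O)C[C@@H]3[C@H]1C(=O)C(C)C(=O)/C=C/CCCCCCC)CC2=O | intermediate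
20 | dihydropyranone (C10=C24 vinylogous ester, C23 ketone; ketones at C18 and C27) | CCCCCCC/C=C/C=1O[C@@]23C(=O)O[C@]4(CC(=O)C[C@@H]4[C@H]2C(=O)C=1C)CC3=O | intermediate
21 | glycal-type triol (C23–OH mixture; C18–OH and C27–OH as in 22) | CCCCCCC/C=C/C=1O[C@@]23C(=O)O[C@]4(C[C@H](O)C[C@@H]4[C@H]2C(O)C=1C)C[C@H]3O | intermediate
22 | target lactone (10R,12S,16R,18R,21R,22R,27R by SMILES position; E-nonenyl) | CCCCCCC/C=C/[C@H]1O[C@@]23C(=O)O[C@]4(C[C@H](O)C[C@@H]4[C@H]2C=C1C)C[C@H]3O | target

## Step count and risks

Total: 10 steps. Longest linear sequence: 8 steps (2 → 3 → 4 → 5 → 7 → 8 → 9 → 10).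

**Step 3 (the new annulation).**
- Risks: the bond between the fully substituted C12 and the branched C22 may form slowly; 7 may isomerise to the endocyclic enone; the C12/C22 diastereoselectivity is unproven.
- Which pseudo-enantiomeric catalyst gives the required series is not predicted here and is fixed in the first run; the cupreine analogue gives the mirror-image series.
- Fallback (known auxiliary chemistry), setting out from 3 and coming back at 9: 3 is condensed with 1-phenylethanamine (used as whichever enantiomer delivers the 12S adduct; TsOH cat., toluene, water removal) to the hydrogen-bonded enamino ester F1. F1 and 7 are heated (THF, MgBr2·OEt2, 40 °C) in a d'Angelo-type auxiliary-controlled Michael addition to give the imine F2. F2 is hydrolysed (10% aqueous AcOH) to isolated 8, and 8 is closed with DBU in toluene (Robinson-type aldol addition) to 9. The sense of induction is assigned by a test reaction.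

**Step 8 (oxidation and cyclodehydration).**
- Risks: the enol oxygen of diketone 19 can add 6-endo to the C8=C9 enone and give an isomeric pyranone; the C12-hydroxy C27-ketone can undergo an acyloin shift.
- Fallback, setting out from 18 and coming back at 20: the C10 carbonyl is tied up before any diketone exists. PPTS in MeOH converts 18 into the cyclic methyl ketal F3 (O11 on C10). Dess–Martin oxidation gives the keto ketal F4. TsOH then eliminates methanol from the 2-methoxytetrahydropyran-4-one to give 20.

**Step 10 (Ferrier reduction).**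
- Risks: hydride may add at C23 or C8 instead of C10, or from the face next to the lactone carbonyl; the product is the less stable C10 epimer and can re-ionise; in step 9 the C23 alkoxide can translactonise onto C13.
- Fallback, setting out from 20 and coming back at 22, with no C23 alcohol and no acid: LiBH(s-Bu)3 (3.5 equiv, THF, −78 °C) reduces the C18 and C27 ketones and adds hydride 1,4 at C10 from the open face. The resulting enolate is trapped with N-(5-chloropyridin-2-yl)bis(trifluoromethanesulfonyl)imide as the enol triflate F5. Pd(OAc)2, PPh3, HCO2H and Bu3N in DMF at 60 °C then replace the triflate by hydrogen to give 22.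

Further compounds

F1 | step 3 | ethyl (2E)-2-[(4-methoxybenzyl)oxy]-3-[(1-phenylethyl)amino]but-2-enoate (one enantiomer; auxiliary stereocentre left unspecified in the SMILES of F1 and F2) | CCOC(=O)/C(=C(\NC(C)c1ccccc1)C)OCc1ccc(OC)cc1
F2 | step 3 | 1-phenylethyl imine of 8 at the acetyl carbonyl | CCOC(=O)[C@@](OCc1ccc(OC)cc1)(C(C)=NC(C)c1ccccc1)[C@H](C(OC)OC)[C@H]1CC2(OCCO2)CC1=O
F3 | step 8 | cyclic methyl ketal of 18 (O11–C10(OMe) ring, C23–OH, C27–OH) | CCCCCCC/C=C/C1(OC)O[C@@]23C(=O)O[C@]4(CC(=O)C[C@@H]4[C@H]2C(O)C1C)CC3O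
F4 | step 8 | keto ketal (C23 and C27 ketones, C10 methyl ketal) | CCCCCCC/C=C/C1(OC)O[C@@]23C(=O)O[C@]4(CC(=O)C[C@@H]4[C@H]2C(=O)C1C)CC3=O
F5 | step 10 | C23 enol triflate of the target skeleton (C10–H, C18–OH, C27–OH as in 22) | CCCCCCC/C=C/[C@H]1O[C@@]23C(=O)O[C@]4(C[C@H](O)C[C@@H]4[C@H]2C(OS(=O)(=O)C(F)(F)F)=C1C)C[C@H]3O
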